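**Remarks.** Ring C is numbered C1 (ketone next to the CH2), C2 (carries the coumarin), C3 (CH), C4 (ketone next to the carbinol), C5 (carbinol), C6 (CH2); the same labels are kept for open-chain compounds. Racemic but-3-yn-2-ol is used because its stereocentre is erased in step 6, so compounds 5, 7–10 and 12 are racemates. The quinine-derived amine in step 10 is assumed, from a working model only, to deliver the (R)-carbinol.

## Analysis of the target

The target is a 7-methoxycoumarin (rings A and B) joined through its C3 to C2 of a cyclohex-2-ene-1,4-dione (ring C: C1=O, C2 aryl, C3–H, C4=O, C5(OH)(prenyl), C6H2). The only stereocentre is C5, an (R)-configured tertiary carbinol bearing the prenyl group. It stands alone, so nothing in the molecule can relay configuration to it and it must come from reagent or catalyst control. The C5 hydroxyl is β to the C1 ketone and α to the C4 ketone: loss of water across C5–C6 leads irreversibly to the achiral quinone level, and retro-aldol cleavage of C5–C6 is also open. The prenyl alkene is sensitive to acid (cyclisation onto the C5 hydroxyl) and sits β,γ to a carbonyl in every open-chain precursor; the coumarin lactone and the enedione accept nucleophiles and bases. The difficulty is therefore to create an isolated, oxygenated quaternary centre late, under near-neutral conditions, with every ring carbon already at its final oxidation level. The strategy rests on the C1(=O)–C6H2–C5(OH) unit being an aldol retron: C6 is the α-carbon of a ketone whose other α-position (C2) is sp2, so in the open chain it is the methyl group of a methyl ketone and the only position that can become an enamine. The cis C2=C3 bond holds that methyl group next to a C5 prenyl ketone, and C4 is kept as a ketal.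

## Retrosynthetic reasoning

**19 to 18.** Only the two C4–O bonds of a dimethyl ketal are restored. C4 is masked because a free C4 ketone would offer the donor carbon a second, five-membered closure and because the hydroxy-enedione is the most fragile state of the molecule. The forward step is a mild aqueous acid hydrolysis that touches no bond at C5.

**18 to 17.** The C5–C6 bond is cut. It is the only ring bond whose formation also creates the stereocentre; cutting C1–C2 or C3–C4 instead would require C5 to be made beforehand in an acyclic fragment. The cut opens ring C to a chain in which C6 is a methyl group and C5 a ketone. The forward reaction is an amine-catalysed aldol closure in the 6-(enolendo)-exo-trig mode (both C6 and C1 end up in the ring, as in the Hajos–Parrish reaction). It has to form the enamine at C6 only, choose one face of the C5 carbonyl, and find the C2=C3 bond in the Z geometry.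

**17 to 15 and 16.** The two terminal methyl groups of the prenyl unit are removed, leaving an allyl ketone. The C5 acyl carbon must be bonded to the CH2 end of the prenyl group, whereas prenyl-metal reagents deliver their tertiary end; an allyl reagent has no such ambiguity. Cross-metathesis with 16 adds the methyl groups, and it is placed after the triple bond has been consumed so that enyne metathesis cannot compete.

**15 to 14 and 3.** The bond between C2 and the coumarin C3 is cut. Forming C2=C3 by a carbonyl condensation instead would leave the geometry to thermodynamics, which is expected to place the acetyl group trans to the bulky C4. A cross-coupling with retention transfers the geometry of a vinyl–tin bond to the product.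

**14 to 13.** Hydrogen and tin are removed from C3 and C2. In the forward direction syn addition of a tin hydride to ynone 13 places tin α to the conjugated carbonyl (C2), which is also the less hindered alkyne carbon. Because H and Sn arrive on the same side, C1 and C4 end up cis, which is the Z relationship the ring closure needs.

**13 to 12 to 10 and 11.** C1 is taken back to a carbinol, because it must not be a ketone while an organomagnesium reagent is in use. The C5–CH2 bond is then cut: the N-methoxy-N-methylamide of 10 is the acyl donor for the allyl reagent 11.

**10 to 8 to 5 and 6.** The C4 ketal is taken back to the ketone of 8, and the C3–C4 bond is cut to the lithium acetylide 7 (from 5) and the oxamide 6. Compound 6 is a C4–C5 unit with two identical ends that the first addition differentiates: C4 becomes a ketone, then the ketal, and C5 remains an amide for the later acyl substitution.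

**5 to 4 and 3 to 1.** A silyl ether on 4 carries the C1 oxygen through the organolithium step. Bromination of 1 at C3 provides the coupling partner 3.

## Alternatives that were turned down

**Alternative 1:** The C1–C6 and C5–O bonds are disconnected through a 2-isoxazoline as a masked β-hydroxy ketone. In the forward key step the nitrile oxide generated from hydroximoyl chloride A1 adds to the zinc alkoxide of the 1,1-disubstituted allylic alcohol A2 in the presence of a dialkylzinc and a tartrate ester, giving isoxazoline A3 with C5 set.
- For it: hydroxyl-directed, tartrate-controlled cycloadditions are a well-established way to make an oxygenated quaternary centre with a predictable sense, and the zinc alkoxide steers the dipole away from the prenyl alkene. On predictability of the configuration this route is stronger than a face-selective ketone aldol.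
- Against it: A3 contains only five of the six ring-C carbons (C3 is missing), ring C is not closed, and C4 is at the alcohol level. After the cycloaddition the N–O bond must be cleaved in the presence of a coumarin and a prenyl alkene, C4 raised by two oxidation levels, a one-carbon unit inserted between C2 and C4, the ring closed and the C2=C3 unsaturation introduced. The nitrile oxide also sits next to an acidic methylene and is prone to dimerise.
- Comparison: the chosen route gives up some certainty about the sense of induction, but it closes the ring and sets C5 in one catalytic step on a precursor that has every carbon at the correct oxidation level, one step from the target.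

**Alternative 2:** The C1–C2 acyl–vinyl bond is disconnected. In the forward key step the phenyl thioester and the vinylstannane of open-chain A4 are joined intramolecularly by a zerovalent palladium catalyst with a copper carboxylate (monovalent copper) in a Liebeskind–Srogl-type coupling, giving the C5 silyl ether A5.
- For it: the ring closure is neutral and irreversible, so there is no retro-aldol and no ketal at C4. On robustness of the ring-forming event it is as strong as or stronger than an aldol.
- Against it: the step creates no stereocentre. C5 must be built earlier as a protected quaternary carbinol flanked by a ketone and a thioester-bearing CH2, which is an unsolved aldol-type problem moved to an acyclic, elimination-prone intermediate. The stannane in A4 is α-aryl and β to the C4 carbonyl, so tin transfer is slow and the geometry must be controlled separately. The final removal of a tertiary silyl ether β to a ketone invites elimination to the quinone level.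
- Comparison: the sequence is longer (stereocentre, stannane and thioester installed separately). The chosen route merges ring closure and stereocentre formation and ends with a ketal hydrolysis.

**Alternative 3:** The C4–C5 and C6–C1 bonds are disconnected in a [4+2] sense. In the forward key step diene A6 and the α-acyloxyacrolein A7 combine under a chiral primary ammonium salt to give cyclohexene A8 with C5 set.
- For it: two ring bonds and the stereocentre are made in one convergent step, the regiochemistry follows from the 2-substituted diene, and iminium-activated α-acyloxyacroleins are known to give high, predictable enantioselectivity. On convergence and documented enantiocontrol it is stronger.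
- Against it: A8 has the wrong oxidation level at four positions. C1 and C4 are CH2 groups that both need allylic oxidation on an electron-poor alkene, the formyl group must be turned into prenyl (a one-carbon homologation and an olefination at a neopentyl centre), and the ester must be removed. Once C1 is a ketone the C5 acyloxy group is a β-leaving group. Diene A6 is cross-conjugated, electron-poor and likely to dimerise.
- Comparison: the cycloaddition is followed by a long and hazardous oxidation sequence. The chosen aldol forms ring C with all oxygen functions in place.

Key step: step 10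

## Route

Step 1
Reactants: 1 7-methoxy-2H-chromen-2-one (7-methoxycoumarin)
Product: 3 3-bromo-7-methoxy-2H-chromen-2-one, via dibromide 2 (not isolated)
Conditions: Br2, CH2Cl2, 0 °C → rt; then Et3N, 0 °C → rt
Reagents that add atoms: bromine, BrBr
Why: Bromine adds to the pyranone C3=C4 bond (the C4 cation is stabilised by the para 7-methoxy group) and base removes HBr through the acidic C3 hydrogen; this addition–dehydrobromination is the standard route to 3-bromocoumarins.

Step 2
Reactants: 4 but-3-yn-2-ol (racemic)
Product: 5 tert-butyl(but-3-yn-2-yloxy)dimethylsilane
Conditions: TBSCl, imidazole, DMF, rt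
Reagents that add atoms: tert-butyldimethylsilyl chloride, CC(C)(C)[Si](C)(C)Cl
Why: Standard silylation of a secondary alcohol; the ether survives n-BuLi and keeps the γ-oxygen of the later ynone from reacting.

Step 3
Reactants: 5 tert-butyl(but-3-yn-2-yloxy)dimethylsilane; 6 N,N'-dimethoxy-N,N'-dimethyloxamide
Product: 8 5-[(tert-butyldimethylsilyl)oxy]-N-methoxy-N-methyl-2-oxohex-3-ynamide, via lithium acetylide 7 (not isolated)
Conditions: n-BuLi, THF, −78 °C; then 6 (1.5 equiv), −78 → −40 °C; aq. NH4Cl
Reagents that add atoms: none
Why: Weinreb-type acyl substitution: the acetylide adds once to the bis(N-methoxy-N-methyl)amide and the chelated tetrahedral adduct persists until work-up, so the second amide is untouched and C3–C4 is formed with C4 as a ketone.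

Step 4
Reactants: 8 5-[(tert-butyldimethylsilyl)oxy]-N-methoxy-N-methyl-2-oxohex-3-ynamide
Product: 10 5-hydroxy-N,2,2-trimethoxy-N-methylhex-3-ynamide, via silyl ether ketal 9 (not isolated)
Conditions: HC(OMe)3, MeOH, TsOH·H2O (cat.), 45 °C
Reagents that add atoms: trimethyl orthoformate, COC(OC)OC; methanol, CO
Why: Acid-catalysed ketalisation with an orthoformate as water scavenger, as used for α-keto esters and amides; the electron-poor C4 ketone is hemiketalised at once in methanol, which takes the triple bond out of conjugation, and the amide carbonyl does not ketalise. The acidic methanol then cleaves the silyl ether by methanolysis.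

Step 5
Reactants: 10 5-hydroxy-N,2,2-trimethoxy-N-methylhex-3-ynamide; 11 allylmagnesium bromide
Product: 12 8-hydroxy-5,5-dimethoxynon-1-en-6-yn-4-one
Conditions: 11 (3 equiv), THF, −78 → −20 °C; aq. NH4Cl at −78 °C
Reagents that add atoms: none
Why: Weinreb ketone synthesis: one equivalent deprotonates the hydroxyl, and the magnesium chelate of the tetrahedral adduct (N-methoxy and ketal oxygens) prevents a second addition. The allyl reagent has no α/γ ambiguity, and the cold buffered quench keeps the new alkene out of conjugation.

Step 6
Reactants: 12 8-hydroxy-5,5-dimethoxynon-1-en-6-yn-4-one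
Product: 13 5,5-dimethoxynon-8-en-3-yne-2,6-dione
Conditions: Dess–Martin periodinane, CH2Cl2, 0 °C → rt
Reagents that add atoms: none
Why: Dess–Martin oxidation of the only alcohol, a secondary propargylic carbinol, gives the ynone under non-basic conditions that leave the allyl ketone and the ketal alone.

Step 7
Reactants: 13 5,5-dimethoxynon-8-en-3-yne-2,6-dione
Product: 14 (3E)-5,5-dimethoxy-3-(tributylstannyl)nona-3,8-diene-2,6-dione
Conditions: Bu3SnH (1.05 equiv, slow addition), Pd(PPh3)4 (2 mol %), THF, 0 °C
Reagents that add atoms: tributyltin hydride, CCCC[SnH](CCCC)CCCC
Why: Palladium-catalysed hydrostannation of an alkynyl ketone is a syn addition that places tin on the carbon α to the conjugated carbonyl (C2), here also the less hindered alkyne carbon, so electronic and steric bias agree. Syn delivery of H and Sn fixes the acetyl group and C4 on the same side, and the alkyne reacts far faster than the terminal alkene.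

Step 8
Reactants: 14 (3E)-5,5-dimethoxy-3-(tributylstannyl)nona-3,8-diene-2,6-dione; 3 3-bromo-7-methoxy-2H-chromen-2-one
Product: 15 3-[(3Z)-5,5-dimethoxy-2,6-dioxonona-3,8-dien-3-yl]-7-methoxy-2H-chromen-2-one
Conditions: Pd2(dba)3, P(2-furyl)3, CuI, NMP, 45 °C
Reagents that add atoms: none
Why: Stille coupling with copper co-catalysis, the usual remedy for hindered α-stannyl enones, proceeds with retention at the vinyl carbon, so the coumarin replaces tin and the acetyl group stays cis to C4 (Z). The fluoride-free, neutral medium spares the allyl ketone and the lactone, and 3 is an activated vinyl bromide for oxidative addition.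

Step 9
Reactants: 15 3-[(3Z)-5,5-dimethoxy-2,6-dioxonona-3,8-dien-3-yl]-7-methoxy-2H-chromen-2-one; 16 2-methylbut-2-ene
Product: 17 3-[(3Z)-5,5-dimethoxy-9-methyl-2,6-dioxodeca-3,8-dien-3-yl]-7-methoxy-2H-chromen-2-one
Conditions: second-generation Grubbs catalyst RuCl2(=CHPh)(PCy3)(H2IMes) (5 mol %), 16/CH2Cl2, 35 °C
Reagents that add atoms: none
Why: Olefin cross-metathesis of a terminal alkene with 2-methylbut-2-ene is the standard allyl-to-prenyl conversion. The trisubstituted, electron-poor C2=C3 and coumarin double bonds are inert, and no triple bond remains to divert the carbene.

Step 10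
Reactants: 17 3-[(3Z)-5,5-dimethoxy-9-methyl-2,6-dioxodeca-3,8-dien-3-yl]-7-methoxy-2H-chromen-2-one
Product: 18 3-[(4R)-4-hydroxy-3,3-dimethoxy-4-(3-methylbut-2-en-1-yl)-6-oxocyclohex-1-en-1-yl]-7-methoxy-2H-chromen-2-one
Conditions: 9-amino-9-deoxy-epi-quinine (20 mol %), AcOH (60 mol %), toluene, 0 °C → rt
Reagents that add atoms: none
Why: The primary amine condenses with the C1 enone carbonyl to a ketiminium ion that can lose a proton only from the C6 methyl group (C2 is sp2 and C4 carries no hydrogen), giving a cross-conjugated 2-aminodiene. Its C6 terminus adds to the C5 carbonyl, which is activated by the two α-oxygens and by a hydrogen bond from the protonated quinuclidine, and hydrolysis of the cyclic ketimine returns the catalyst and the ketol. The closest known reaction type is the chiral-amine-catalysed intramolecular ketone–ketone aldol of the Hajos–Parrish family, in its cinchona primary-amine form for acyclic diketones. Ring C closes in the same 6-(enolendo)-exo-trig mode, with both C6 and C1 inside the new ring. C5 is the only new stereocentre and is under catalyst control: the hydrogen-bonded closed transition state has to tell the ring ketal carbon C4 from the exocyclic prenyl CH2, and the quinine-derived amine is expected to give the (R)-carbinol. Chemoselectivity rests on the substrate: the C5 ketone is neopentyl-like and its iminium ion is destabilised by the ketal, so it acts as acceptor and not as donor, and the C4 ketal rules out five-ring closure. The Z alkene fixed in steps 7 and 8 holds C6 within reach of C5, and reversible conjugate addition of the amine at C3 can return any E isomer. Weak acid and low temperature keep the tertiary ketol from losing water.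

Step 11
Reactants: 18 3-[(4R)-4-hydroxy-3,3-dimethoxy-4-(3-methylbut-2-en-1-yl)-6-oxocyclohex-1-en-1-yl]-7-methoxy-2H-chromen-2-one
Product: 19 3-[(4R)-4-hydroxy-4-(3-methylbut-2-en-1-yl)-3,6-dioxocyclohex-1-en-1-yl]-7-methoxy-2H-chromen-2-one
Conditions: 1 M aq. HCl, THF, 0 °C → rt
Reagents that add atoms: water, O
Why: Acid-catalysed ketal hydrolysis through the C4 oxocarbenium ion unveils the enedione without breaking any bond at C5, so the configuration is kept. Dilute acid at low temperature is chosen because the product can lose water towards the quinone and the prenyl alkene is acid-sensitive.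

## Compound list

1 | 7-methoxy-2H-chromen-2-one | COc1ccc2ccc(=O)oc2c1 | starting material
2 | rac-trans-3,4-dibromo-7-methoxy-3,4-dihydro-2H-chromen-2-one (one enantiomer drawn) | COc1ccc2c(c1)OC(=O)[C@@H](Br)[C@@H]2Br | intermediate
3 | 3-bromo-7-methoxy-2H-chromen-2-one | COc1ccc2cc(Br)c(=O)oc2c1 | intermediate
4 | but-3-yn-2-ol (racemic) | CC(O)C#C | starting material
5 | tert-butyl(but-3-yn-2-yloxy)dimethylsilane (racemic) | CC(O[Si](C)(C)C(C)(C)C)C#C | intermediate
6 | N,N'-dimethoxy-N,N'-dimethyloxamide | CON(C)C(=O)C(=O)N(C)OC | starting material
7 | {3-[(tert-butyldimethylsilyl)oxy]but-1-yn-1-yl}lithium (racemic) | CC(O[Si](C)(C)C(C)(C)C)C#C[Li] | intermediate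
8 | 5-[(tert-butyldimethylsilyl)oxy]-N-methoxy-N-methyl-2-oxohex-3-ynamide (racemic) | CC(O[Si](C)(C)C(C)(C)C)C#CC(=O)C(=O)N(C)OC | intermediate
9 | 5-[(tert-butyldimethylsilyl)oxy]-N,2,2-trimethoxy-N-methylhex-3-ynamide (racemic) | CC(O[Si](C)(C)C(C)(C)C)C#CC(OC)(OC)C(=O)N(C)OC | intermediate
10 | 5-hydroxy-N,2,2-trimethoxy-N-methylhex-3-ynamide (racemic) | CC(O)C#CC(OC)(OC)C(=O)N(C)OC | intermediate
11 | allylmagnesium bromide | C=CC[Mg]Br | starting material
12 | 8-hydroxy-5,5-dimethoxynon-1-en-6-yn-4-one (racemic) | CC(O)C#CC(OC)(OC)C(=O)CC=C | intermediate
13 | 5,5-dimethoxynon-8-en-3-yne-2,6-dione | CC(=O)C#CC(OC)(OC)C(=O)CC=C | intermediate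
14 | (3E)-5,5-dimethoxy-3-(tributylstannyl)nona-3,8-diene-2,6-dione | CC(=O)/C(=C\C(OC)(OC)C(=O)CC=C)[Sn](CCCC)(CCCC)CCCC | intermediate
15 | 3-[(3Z)-5,5-dimethoxy-2,6-dioxonona-3,8-dien-3-yl]-7-methoxy-2H-chromen-2-one | CC(=O)/C(=C\C(OC)(OC)C(=O)CC=C)c1cc2ccc(OC)cc2oc1=O | intermediate
16 | 2-methylbut-2-ene | CC=C(C)C | starting material
17 | 3-[(3Z)-5,5-dimethoxy-9-methyl-2,6-dioxodeca-3,8-dien-3-yl]-7-methoxy-2H-chromen-2-one | CC(=O)/C(=C\C(OC)(OC)C(=O)CC=C(C)C)c1cc2ccc(OC)cc2oc1=O | intermediate
18 | 3-[(4R)-4-hydroxy-3,3-dimethoxy-4-(3-methylbut-2-en-1-yl)-6-oxocyclohex-1-en-1-yl]-7-methoxy-2H-chromen-2-one | COc1ccc2cc(C3=CC(OC)(OC)[C@@](O)(CC=C(C)C)CC3=O)c(=O)oc2c1 | intermediate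
19 | 3-[(4R)-4-hydroxy-4-(3-methylbut-2-en-1-yl)-3,6-dioxocyclohex-1-en-1-yl]-7-methoxy-2H-chromen-2-one | COc1ccc2cc(C3=CC(=O)[C@@](O)(CC=C(C)C)CC3=O)c(=O)oc2c1 | target

## Step count and least certain steps

Total: 11 steps. Longest linear sequence: 10 steps (steps 2–11, from 4); step 1 is a one-step branch that joins at step 8.

**Step 10 (key step).** Several things can go wrong.
- The two faces of the C5 carbonyl differ only in the prenyl CH2 versus the ring ketal carbon, and the sense of induction comes from a working model, so facial selectivity may be low or reversed. The quinidine-derived pseudo-enantiomer of the catalyst is the first variation within the step.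
- Z-to-E isomerisation may outrun cyclisation without the E isomer being returned.
- Condensation of the amine at the C5 ketone would open a different six-ring closure onto C1, or move the prenyl double bond into conjugation.
- The tertiary ketol may lose water towards the quinone monoketal.

Fallback: from 17 the ring is closed without asymmetric induction by an achiral amine salt (pyrrolidine/AcOH or benzylamine/AcOH, toluene, rt) to give the racemic ketol F1. Preparative chromatography on a chiral stationary phase then separates 18 from the (S)-enantiomer F2, and the route is rejoined at 18.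

**Step 4.** Conjugate addition of methanol to the doubly activated triple bond may compete with ketalisation, or the reaction may stall at the hemiketal because the C4 oxocarbenium ion is destabilised by the neighbouring amide.

Fallback: from 8 the ketal is made without any free alcohol by silyl transfer (MeOSiMe3, catalytic Me3SiOTf, CH2Cl2, −78 → −20 °C). This keeps the silyl ether and gives 9 as an isolated compound, and the silyl group is then removed in a separate operation with HF·pyridine to rejoin at 10. No compound outside the list is made (F0).

**Step 8.** Tin-to-palladium transfer from the geminally acylated, α-branched vinylstannane may be slow, leading to protodestannylation, cine substitution or loss of the alkene geometry (a 1,3-shift of tin to the carbonyl oxygen can scramble it).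

Fallback: the polarity of the coupling is reversed. From 14, iododestannylation (I2, CH2Cl2, 0 °C, retention) gives the (3E)-α-iodo enone F3. From 3, Miyaura borylation (B2pin2, KOAc, PdCl2(dppf), dioxane, 80 °C) gives the coumarin-3-ylboronic pinacol ester F4. Suzuki–Miyaura coupling of F3 with F4 (PdCl2(PhCN)2, AsPh3, Ag2O, THF–H2O, rt) rejoins the route at 15.

**Step 5.** The new double bond may migrate into conjugation with the C5 ketone during the basic work-up, and the allyl reagent may add across the triple bond under direction of the neighbouring alkoxide if the temperature rises.

Fallback: from 10 the amide is reduced to the aldehyde F5 (LiAlH4, THF, −78 °C), 11 is added at −78 °C to give the diol F6 (mixture of diastereomers), and both carbinols are oxidised together with Dess–Martin periodinane to rejoin at 13. The β,γ-unsaturated ketone is then first formed under non-basic conditions.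

## Further compounds

F1 | step 10 | racemic 3-[4-hydroxy-3,3-dimethoxy-4-(3-methylbut-2-en-1-yl)-6-oxocyclohex-1-en-1-yl]-7-methoxy-2H-chromen-2-one | COc1ccc2cc(C3=CC(OC)(OC)C(O)(CC=C(C)C)CC3=O)c(=O)oc2c1
F2 | step 10 | 3-[(4S)-4-hydroxy-3,3-dimethoxy-4-(3-methylbut-2-en-1-yl)-6-oxocyclohex-1-en-1-yl]-7-methoxy-2H-chromen-2-one | COc1ccc2cc(C3=CC(OC)(OC)[C@](O)(CC=C(C)C)CC3=O)c(=O)oc2c1
F0 | step 4 | none | none
F3 | step 8 | (3E)-3-iodo-5,5-dimethoxynona-3,8-diene-2,6-dione | CC(=O)/C(I)=C\C(OC)(OC)C(=O)CC=C
F4 | step 8 | 7-methoxy-3-(4,4,5,5-tetramethyl-1,3,2-dioxaborolan-2-yl)-2H-chromen-2-one | COc1ccc2cc(B3OC(C)(C)C(C)(C)O3)c(=O)oc2c1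
F5 | step 5 | 5-hydroxy-2,2-dimethoxyhex-3-ynal (racemic) | CC(O)C#CC(OC)(OC)C=O
F6 | step 5 | 5,5-dimethoxynon-1-en-6-yne-4,8-diol (mixture of diastereomers) | CC(O)C#CC(OC)(OC)C(O)CC=C
A1 | alternative 1 | N-hydroxy-2-(7-methoxy-2-oxo-2H-chromen-3-yl)ethanimidoyl chloride | COc1ccc2cc(CC(Cl)=NO)c(=O)oc2c1
A2 | alternative 1 | 5-methyl-2-methylidenehex-4-en-1-ol | C=C(CO)CC=C(C)C
A3 | alternative 1 | 3-{[(5R)-5-(hydroxymethyl)-5-(3-methylbut-2-en-1-yl)-4,5-dihydro-1,2-oxazol-3-yl]methyl}-7-methoxy-2H-chromen-2-one | OC[C@@]1(CC=C(C)C)CC(Cc2cc3ccc(OC)cc3oc2=O)=NO1
A4 | alternative 2 | S-phenyl (3R,5Z)-6-(7-methoxy-2-oxo-2H-chromen-3-yl)-3-(3-methylbut-2-en-1-yl)-4-oxo-6-(tributylstannyl)-3-[(triethylsilyl)oxy]hex-5-enethioate | CCCC[Sn](CCCC)(CCCC)/C(=C\C(=O)[C@@](O[Si](CC)(CC)CC)(CC=C(C)C)CC(=O)Sc1ccccc1)c1cc2ccc(OC)cc2oc1=O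
A5 | alternative 2 | 7-methoxy-3-{(4R)-4-(3-methylbut-2-en-1-yl)-3,6-dioxo-4-[(triethylsilyl)oxy]cyclohex-1-en-1-yl}-2H-chromen-2-one | COc1ccc2cc(C3=CC(=O)[C@@](O[Si](CC)(CC)CC)(CC=C(C)C)CC3=O)c(=O)oc2c1
A6 | alternative 3 | 3-(buta-1,3-dien-2-yl)-7-methoxy-2H-chromen-2-one | C=CC(=C)c1cc2ccc(OC)cc2oc1=O
A7 | alternative 3 | 3-oxoprop-1-en-2-yl benzoate | C=C(C=O)OC(=O)c1ccccc1
A8 | alternative 3 | (1R)-1-formyl-4-(7-methoxy-2-oxo-2H-chromen-3-yl)cyclohex-3-en-1-yl benzoate | COc1ccc2cc(C3=CC[C@@](OC(=O)c4ccccc4)(C=O)CC3)c(=O)oc2c1
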